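The only ring is the purchased benzene of the methylhydroquinone; everything else is acyclic. The bond-forming event on which the route rests cuts both C–C bonds at the lone ketone carbon, which sits between the allylic CH2 of the C(CH3)=CH–CH2–aryl unit and the vinylic CH of the CH=C(CH3) dienyl chain. A palladium-catalysed carbonylative Stille coupling joins an (E)-allylic chloride bearing the bis-silylated hydroquinone, carbon monoxide and an (E,E)-dienylstannane bearing the silylated (R)-carbinol. The base-sensitive skipped allyl vinyl ketone and the full C27 skeleton thus arise in one neutral operation, and no ring is formed. The stereocentre comes from a catalytic asymmetric propargylation, the three E-alkenes from two methylaluminations and one SeO2 oxidation, and buffered fluoride finally frees the three hydroxyls.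

Key step: step 15

Assumption: the (R)-configured binaphthyl phosphoric acid is taken to direct addition to the Re face of aldehyde 1, the face that leads to the (R)-carbinol; should the sense of induction prove opposite for this enal, the (S)-acid is used in step 1 and nothing else changes. TBS = tert-butyldimethylsilyl throughout.

Step 1
Reactants: 1 3-methylbut-2-enal; 2 allenylboronic acid pinacol ester
Product: 4 (R)-6-methylhept-5-en-1-yn-4-ol, via O-pinacolboryl ether 3 (not isolated)
Conditions: (R)-3,3'-bis(2,4,6-triisopropylphenyl)-1,1'-binaphthyl-2,2'-diyl hydrogen phosphate (10 mol%), 4 Å molecular sieves, toluene, −20 °C; then aqueous NaHCO3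
Reagents that add atoms: none
Why: Chiral Brønsted acid-catalysed propargylation (allenylboration) passes through a closed six-membered transition state in which the phosphate holds both the boronate oxygen and the formyl hydrogen, so the propargyl group is delivered to one face of the aldehyde, which sets the (R)-carbinol, and only the homopropargylic alcohol forms.

Step 2
Reactants: 4 (R)-6-methylhept-5-en-1-yn-4-ol
Product: 5 (R)-tert-butyldimethyl[(6-methylhept-5-en-1-yn-4-yl)oxy]silane
Conditions: TBSCl, imidazole, DMF, 0 °C to rt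
Reagents that add atoms: tert-butyldimethylsilyl chloride, CC(C)(C)[Si](C)(C)Cl
Why: Routine imidazole-promoted silylation of a secondary alcohol, placed before the carbometalation so that the ionisable allylic carbinol never meets Me3Al as a free alkoxide and the volatile alcohol is handled only once; the stereocentre is not involved.

Step 3
Reactants: 5 (R)-tert-butyldimethyl[(6-methylhept-5-en-1-yn-4-yl)oxy]silane
Product: 7 (R,E)-tert-butyl[(1-iodo-2,6-dimethylhepta-1,5-dien-4-yl)oxy]dimethylsilane, via alkenyldimethylalane 6 (not isolated)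
Conditions: Me3Al (2.5 equiv), Cp2ZrCl2 (0.25 equiv), CH2Cl2, 0 °C to rt; then I2, THF, −30 to 0 °C
Reagents that add atoms: trimethylaluminium, C[Al](C)C; iodine, II
Why: Negishi zirconium-catalysed carboalumination adds CH3 and aluminium syn across the terminal alkyne with aluminium on the terminal carbon, and iodinolysis of the C–Al bond with retention gives the (E)-2-methyl-1-iodoalkene while the trisubstituted alkene and the silyl ether stay inert.

Step 4
Reactants: 7 (R,E)-tert-butyl[(1-iodo-2,6-dimethylhepta-1,5-dien-4-yl)oxy]dimethylsilane; 8 4-bromo-1-(trimethylsilyl)but-1-yne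
Product: 11 (R,E)-tert-butyl{[6,10-dimethyl-1-(trimethylsilyl)undeca-5,9-dien-1-yn-8-yl]oxy}dimethylsilane, via Grignard reagent 9 (not isolated), via alkylzinc bromide 10 (not isolated)
Conditions: 8, Mg, THF, rt; ZnBr2, THF, 0 °C; then 7, Pd(PPh3)4 (5 mol%), THF, rt to 40 °C
Reagents that add atoms: none
Why: Negishi coupling of a primary alkylzinc halide with an alkenyl iodide proceeds with retention at the sp2 carbon, so the E-geometry of 7 is carried into the 1,5-diene, and the C-silyl cap keeps the alkyne inert to magnesium, zinc and palladium.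

Step 5
Reactants: 11 (R,E)-tert-butyl{[6,10-dimethyl-1-(trimethylsilyl)undeca-5,9-dien-1-yn-8-yl]oxy}dimethylsilane
Product: 12 (R,E)-tert-butyl[(6,10-dimethylundeca-5,9-dien-1-yn-8-yl)oxy]dimethylsilane
Conditions: K2CO3 (0.3 equiv), MeOH, rt
Reagents that add atoms: none
Why: Methoxide-catalysed methanolysis cleaves the alkynyl C–Si bond selectively because the acetylide is a far better leaving group than the alkoxide of the hindered alkyl TBS ether, which therefore remains.

Step 6
Reactants: 12 (R,E)-tert-butyl[(6,10-dimethylundeca-5,9-dien-1-yn-8-yl)oxy]dimethylsilane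
Product: 14 tert-butyl{[(4R,6E,10E)-11-iodo-2,6,10-trimethylundeca-2,6,10-trien-4-yl]oxy}dimethylsilane, via dienyldimethylalane 13 (not isolated)
Conditions: Me3Al (2.5 equiv), Cp2ZrCl2 (0.25 equiv), CH2Cl2, 0 °C to rt; then I2, THF, −30 to 0 °C
Reagents that add atoms: trimethylaluminium, C[Al](C)C; iodine, II
Why: A second Negishi carboalumination with iodinolysis installs the second E-trisubstituted alkene by the same syn addition and stereoretentive C–Al cleavage, the two existing trisubstituted alkenes being unreactive toward the methylzirconium species.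

Step 7
Reactants: 14 tert-butyl{[(4R,6E,10E)-11-iodo-2,6,10-trimethylundeca-2,6,10-trien-4-yl]oxy}dimethylsilane
Product: 16 tert-butyldimethyl{[(4R,6E,10E)-2,6,10-trimethyl-11-(tributylstannyl)undeca-2,6,10-trien-4-yl]oxy}silane (fragment 1), via dienyllithium 15 (not isolated)
Conditions: t-BuLi (2.1 equiv), Et2O, −78 °C; then Bu3SnCl, −78 °C to rt; chromatography on Et3N-deactivated silica
Reagents that add atoms: tributyltin chloride, CCCC[Sn](Cl)(CCCC)CCCC
Why: Iodine–lithium exchange is faster than any deprotonation at −78 °C and keeps the alkene geometry, and trapping the alkenyllithium at tin gives the (E)-alkenylstannane required for a stereoretentive transfer to palladium.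

Step 8
Reactants: 17 4-methoxy-2-methylphenol
Product: 18 2-bromo-4-methoxy-6-methylphenol
Conditions: NBS (1.0 equiv), i-Pr2NH (0.1 equiv), CH2Cl2, 0 °C
Reagents that add atoms: N-bromosuccinimide, O=C1CCC(=O)N1Br
Why: Electrophilic aromatic bromination is steered by the free phenol, the strongest donor, to its single open ortho position, the para position being blocked by the methoxy group.

Step 9
Reactants: 18 2-bromo-4-methoxy-6-methylphenol
Product: 19 1-bromo-2,5-dimethoxy-3-methylbenzene
Conditions: MeI, K2CO3, acetone, reflux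
Reagents that add atoms: iodomethane, CI
Why: Williamson O-methylation of the phenoxide removes the acidic proton before metalation and gives a hydroquinone dimethyl ether that can later be unmasked oxidatively.

Step 10
Reactants: 19 1-bromo-2,5-dimethoxy-3-methylbenzene; 20 prenyl bromide (1-bromo-3-methylbut-2-ene)
Product: 23 2,5-dimethoxy-1-methyl-3-(3-methylbut-2-en-1-yl)benzene, via aryllithium 21 (not isolated), via arylcopper 22 (not isolated)
Conditions: n-BuLi, THF, −78 °C; CuBr·SMe2 (1.0 equiv), −78 to −40 °C; then 20, −78 °C to rt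
Reagents that add atoms: none
Why: Bromine–lithium exchange and transmetalation to copper give a soft arylcopper that substitutes the allylic bromide at its primary carbon, since attack at the gem-dimethyl terminus would have to build a quaternary benzylic carbon; this is a standard prenylation of hydroquinone dimethyl ethers.

Step 11
Reactants: 23 2,5-dimethoxy-1-methyl-3-(3-methylbut-2-en-1-yl)benzene
Product: 24 2-methyl-6-(3-methylbut-2-en-1-yl)-1,4-benzoquinone
Conditions: (NH4)2Ce(NO3)6 (2.5 equiv), MeCN/H2O, 0 °C
Reagents that add atoms: water, O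
Why: Oxidative demethylation of a 1,4-dimethoxyarene by two one-electron oxidations with tetravalent cerium, with water adding at the methoxy-bearing carbons and methanol leaving, gives the para-quinone quickly at 0 °C while the isolated trisubstituted alkene is untouched.

Step 12
Reactants: 24 2-methyl-6-(3-methylbut-2-en-1-yl)-1,4-benzoquinone
Product: 26 1,4-bis(tert-butyldimethylsilyloxy)-2-methyl-6-(3-methylbut-2-en-1-yl)benzene, via hydroquinone 25 (not isolated)
Conditions: Na2S2O4, EtOAc/H2O, rt (argon); then crude 25, TBSCl, imidazole, 4-(dimethylamino)pyridine (cat.), DMF, rt to 40 °C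
Reagents that add atoms: tert-butyldimethylsilyl chloride, CC(C)(C)[Si](C)(C)Cl
Why: Dithionite reduces the quinone to the air-sensitive hydroquinone, which is silylated at once on both oxygens; silyl ethers are chosen because they survive the remaining steps and leave with fluoride under non-oxidising, non-basic conditions that the final hydroquinone and skipped enone tolerate.

Step 13
Reactants: 26 1,4-bis(tert-butyldimethylsilyloxy)-2-methyl-6-(3-methylbut-2-en-1-yl)benzene
Product: 28 (E)-4-[2,5-bis(tert-butyldimethylsilyloxy)-3-methylphenyl]-2-methylbut-2-en-1-ol, via enal 27 (not isolated)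
Conditions: SeO2 (0.5 equiv), t-BuOOH (3 equiv), salicylic acid (0.1 equiv), CH2Cl2, 0 °C to rt; then NaBH4, EtOH, 0 °C
Reagents that add atoms: selenium dioxide (oxygen carrier), O=[Se]=O; tert-butyl hydroperoxide (terminal oxidant), CC(C)(C)OO
Why: Catalytic SeO2 allylic oxidation (ene reaction then [2,3]-sigmatropic shift) acts at the more substituted alkene terminus and on the methyl group trans to the chain, giving the (E)-allylic alcohol, and the portion carried on to enal 27 is returned to 28 by NaBH4.

Step 14
Reactants: 28 (E)-4-[2,5-bis(tert-butyldimethylsilyloxy)-3-methylphenyl]-2-methylbut-2-en-1-ol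
Product: 29 1,4-bis(tert-butyldimethylsilyloxy)-2-[(E)-4-chloro-3-methylbut-2-en-1-yl]-6-methylbenzene (fragment 2)
Conditions: NCS, Me2S, CH2Cl2, −20 to 0 °C (reagent premixed before 28 is added)
Reagents that add atoms: N-chlorosuccinimide, O=C1CCC(=O)N1Cl
Why: In this Corey–Kim chlorination the alcohol attacks the chlorosulfonium salt formed from NCS and Me2S and chloride displaces dimethyl sulfoxide at the primary carbon, without allylic transposition or loss of E-geometry and under neutral conditions that spare the aryl silyl ethers.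

Step 15
Reactants: 16 tert-butyldimethyl{[(4R,6E,10E)-2,6,10-trimethyl-11-(tributylstannyl)undeca-2,6,10-trien-4-yl]oxy}silane; 29 1,4-bis(tert-butyldimethylsilyloxy)-2-[(E)-4-chloro-3-methylbut-2-en-1-yl]-6-methylbenzene; 30 carbon monoxide
Product: 31 (2E,6E,10E,13R)-1-[2,5-bis(tert-butyldimethylsilyloxy)-3-methylphenyl]-13-(tert-butyldimethylsilyloxy)-3,7,11,15-tetramethylhexadeca-2,6,10,14-tetraen-5-one
Conditions: Pd2(dba)3 (2.5 mol%), PPh3 (10 mol%), CO (4 atm), THF, 50 °C
Reagents that add atoms: none
Why: Zerovalent palladium ionises the C–Cl bond of 29 to a 2-methyl-substituted pi-allyl complex of divalent palladium, CO inserts at the unsubstituted CH2 terminus to give a but-3-enoyl palladium chloride, the alkenyl group of 16 is transferred from tin with retention, and reductive elimination releases ketone 31 and returns the catalyst. The closest known reaction type is the carbonylative Stille coupling of allylic chlorides with alkenylstannanes, which gives allyl vinyl ketones without migration of the beta,gamma-alkene because neither base nor enolate is present. No ring is closed and no stereocentre is created, and the silylated (R)-carbinol is remote and untouched. Three selectivities are needed: carbonylation over direct allyl–alkenyl coupling, secured by CO pressure and by the slow direct transmetalation of the hindered beta,beta-disubstituted alkenylstannane; bonding at the primary allyl terminus, secured by the steric contrast with the terminus that carries the benzylic CH2; and retention of all three E-alkenes, secured by the syn pi-allyl geometry (which maps onto the E-alkene) and the stereoretentive tin-to-palladium transfer. The silyl ethers, the trisubstituted alkenes and the electron-rich arene are inert to the catalyst, and the phenols must stay capped because a free ortho-hydroxyl would cyclise onto the pi-allyl intermediate.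

Step 16
Reactants: 31 (2E,6E,10E,13R)-1-[2,5-bis(tert-butyldimethylsilyloxy)-3-methylphenyl]-13-(tert-butyldimethylsilyloxy)-3,7,11,15-tetramethylhexadeca-2,6,10,14-tetraen-5-one
Product: 32 (2E,6E,10E,13R)-1-(2,5-dihydroxy-3-methylphenyl)-13-hydroxy-3,7,11,15-tetramethylhexadeca-2,6,10,14-tetraen-5-one (CNP0251818.3)
Conditions: HF·pyridine, excess pyridine, THF, 0 °C to rt (argon, plastic vessel); pH 7 phosphate buffer work-up
Reagents that add atoms: none
Why: Fluoride-mediated desilylation cleaves all three Si–O bonds, and the pyridine buffer keeps the medium neither basic enough to move the beta,gamma-alkene into conjugation or promote air oxidation of the hydroquinone nor acidic enough to ionise the allylic carbinol, so the stereocentre and the three E-alkenes are carried through unchanged.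

Compound list
1 | 3-methylbut-2-enal | CC(C)=CC=O | starting material
2 | allenylboronic acid pinacol ester | C=C=CB1OC(C)(C)C(C)(C)O1 | starting material
3 | (R)-4,4,5,5-tetramethyl-2-[(6-methylhept-5-en-1-yn-4-yl)oxy]-1,3,2-dioxaborolane | C#CC[C@@H](OB1OC(C)(C)C(C)(C)O1)C=C(C)C | intermediate
4 | (R)-6-methylhept-5-en-1-yn-4-ol | C#CC[C@@H](O)C=C(C)C | intermediate
5 | (R)-tert-butyldimethyl[(6-methylhept-5-en-1-yn-4-yl)oxy]silane | C#CC[C@@H](O[Si](C)(C)C(C)(C)C)C=C(C)C | intermediate
6 | [(1E,4R)-4-(tert-butyldimethylsilyloxy)-2,6-dimethylhepta-1,5-dien-1-yl]dimethylaluminium | C[Al](C)/C=C(C)/C[C@@H](O[Si](C)(C)C(C)(C)C)C=C(C)C | intermediate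
7 | (R,E)-tert-butyl[(1-iodo-2,6-dimethylhepta-1,5-dien-4-yl)oxy]dimethylsilane | I/C=C(C)/C[C@@H](O[Si](C)(C)C(C)(C)C)C=C(C)C | intermediate
8 | 4-bromo-1-(trimethylsilyl)but-1-yne | C[Si](C)(C)C#CCCBr | starting material
9 | [4-(trimethylsilyl)but-3-yn-1-yl]magnesium bromide | C[Si](C)(C)C#CCC[Mg]Br | intermediate
10 | [4-(trimethylsilyl)but-3-yn-1-yl]zinc bromide | C[Si](C)(C)C#CCC[Zn]Br | intermediate
11 | (R,E)-tert-butyl{[6,10-dimethyl-1-(trimethylsilyl)undeca-5,9-dien-1-yn-8-yl]oxy}dimethylsilane | C[Si](C)(C)C#CCC/C=C(C)/C[C@@H](O[Si](C)(C)C(C)(C)C)C=C(C)C | intermediate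
12 | (R,E)-tert-butyl[(6,10-dimethylundeca-5,9-dien-1-yn-8-yl)oxy]dimethylsilane | C#CCC/C=C(C)/C[C@@H](O[Si](C)(C)C(C)(C)C)C=C(C)C | intermediate
13 | [(1E,5E,8R)-8-(tert-butyldimethylsilyloxy)-2,6,10-trimethylundeca-1,5,9-trien-1-yl]dimethylaluminium | C[Al](C)/C=C(C)/CC/C=C(C)/C[C@@H](O[Si](C)(C)C(C)(C)C)C=C(C)C | intermediate
14 | tert-butyl{[(4R,6E,10E)-11-iodo-2,6,10-trimethylundeca-2,6,10-trien-4-yl]oxy}dimethylsilane | I/C=C(C)/CC/C=C(C)/C[C@@H](O[Si](C)(C)C(C)(C)C)C=C(C)C | intermediate
15 | [(1E,5E,8R)-8-(tert-butyldimethylsilyloxy)-2,6,10-trimethylundeca-1,5,9-trien-1-yl]lithium | [Li]/C=C(C)/CC/C=C(C)/C[C@@H](O[Si](C)(C)C(C)(C)C)C=C(C)C | intermediate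
16 | tert-butyldimethyl{[(4R,6E,10E)-2,6,10-trimethyl-11-(tributylstannyl)undeca-2,6,10-trien-4-yl]oxy}silane (fragment 1) | CCCC[Sn](CCCC)(CCCC)/C=C(C)/CC/C=C(C)/C[C@@H](O[Si](C)(C)C(C)(C)C)C=C(C)C | intermediate
17 | 4-methoxy-2-methylphenol | COc1ccc(O)c(C)c1 | starting material
18 | 2-bromo-4-methoxy-6-methylphenol | COc1cc(C)c(O)c(Br)c1 | intermediate
19 | 1-bromo-2,5-dimethoxy-3-methylbenzene | COc1cc(C)c(OC)c(Br)c1 | intermediate
20 | prenyl bromide (1-bromo-3-methylbut-2-ene) | CC(C)=CCBr | starting material
21 | (2,5-dimethoxy-3-methylphenyl)lithium | [Li]c1cc(OC)cc(C)c1OC | intermediate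
22 | (2,5-dimethoxy-3-methylphenyl)copper | [Cu]c1cc(OC)cc(C)c1OC | intermediate
23 | 2,5-dimethoxy-1-methyl-3-(3-methylbut-2-en-1-yl)benzene | COc1cc(C)c(OC)c(CC=C(C)C)c1 | intermediate
24 | 2-methyl-6-(3-methylbut-2-en-1-yl)-1,4-benzoquinone | CC1=CC(=O)C=C(CC=C(C)C)C1=O | intermediate
25 | 2-methyl-6-(3-methylbut-2-en-1-yl)benzene-1,4-diol | Cc1cc(O)cc(CC=C(C)C)c1O | intermediate
26 | 1,4-bis(tert-butyldimethylsilyloxy)-2-methyl-6-(3-methylbut-2-en-1-yl)benzene | Cc1cc(O[Si](C)(C)C(C)(C)C)cc(CC=C(C)C)c1O[Si](C)(C)C(C)(C)C | intermediate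
27 | (E)-4-[2,5-bis(tert-butyldimethylsilyloxy)-3-methylphenyl]-2-methylbut-2-enal | Cc1cc(O[Si](C)(C)C(C)(C)C)cc(C/C=C(\C)C=O)c1O[Si](C)(C)C(C)(C)C | intermediate
28 | (E)-4-[2,5-bis(tert-butyldimethylsilyloxy)-3-methylphenyl]-2-methylbut-2-en-1-ol | Cc1cc(O[Si](C)(C)C(C)(C)C)cc(C/C=C(\C)CO)c1O[Si](C)(C)C(C)(C)C | intermediate
29 | 1,4-bis(tert-butyldimethylsilyloxy)-2-[(E)-4-chloro-3-methylbut-2-en-1-yl]-6-methylbenzene (fragment 2) | Cc1cc(O[Si](C)(C)C(C)(C)C)cc(C/C=C(\C)CCl)c1O[Si](C)(C)C(C)(C)C | intermediate
30 | carbon monoxide | [C-]#[O+] | starting material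
31 | (2E,6E,10E,13R)-1-[2,5-bis(tert-butyldimethylsilyloxy)-3-methylphenyl]-13-(tert-butyldimethylsilyloxy)-3,7,11,15-tetramethylhexadeca-2,6,10,14-tetraen-5-one | CC(C)=C[C@H](O[Si](C)(C)C(C)(C)C)C/C(C)=C/CC/C(C)=C/C(=O)C/C(C)=C/Cc1cc(O[Si](C)(C)C(C)(C)C)cc(C)c1O[Si](C)(C)C(C)(C)C | intermediate
32 | (2E,6E,10E,13R)-1-(2,5-dihydroxy-3-methylphenyl)-13-hydroxy-3,7,11,15-tetramethylhexadeca-2,6,10,14-tetraen-5-one (CNP0251818.3) | CC(C)=C[C@H](O)C/C(C)=C/CC/C(C)=C/C(=O)C/C(C)=C/Cc1cc(O)cc(C)c1O | target

Total step count: 16 (seven steps to fragment 1, seven to fragment 2, the union and the deprotection).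
Longest linear sequence: 9 steps (steps 1–7, 15 and 16; the arene arm, steps 8–14, 15 and 16, is equally long).

Steps most likely to fail

1. Step 15. Direct allyl–alkenyl coupling may compete with CO insertion. The tin-to-palladium transfer of the hindered beta,beta-disubstituted alkenyl group may be sluggish. Prolonged heating may let the beta,gamma-alkene drift into conjugation. The fallback sets out from 14 and 29 and returns at 31. Iodide 14 is exchanged with t-BuLi (Et2O, −78 °C) to alkenyllithium 15 and formylated with DMF to the (2E,6E,9R)-dienal F1. Chloride 29 is treated at −78 °C in THF with activated barium, made from BaI2 and two equivalents of lithium biphenylide, to give the allylbarium chloride F2. Allylbarium reagents are known to add to aldehydes through the primary (alpha) carbon with retention of alkene geometry, so F2 should add 1,2 to F1 and give the secondary alcohol F3 as a mixture of carbinol epimers. NaHCO3-buffered Dess–Martin periodinane oxidation should convert both epimers into 31 without moving the beta,gamma-alkene.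

2. Step 13. Conversion may be low, over-oxidation may go to the enal and beyond, and oxidation may compete at the doubly activated benzylic–allylic CH2 or on the electron-rich ring. The fallback sets out from 26 and returns at 28. Dihydroxylation of the prenyl alkene with OsO4 (cat.) and N-methylmorpholine N-oxide gives the diol F4, and NaIO4 cleaves it to the arylacetaldehyde F5. Wittig olefination with the stabilised ylide Ph3P=C(CH3)CO2Et gives the (E)-enoate F6. Reduction with i-Bu2AlH (CH2Cl2, −78 °C) then delivers allylic alcohol 28 with the E-geometry fixed by the ylide.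

3. Step 16. The hindered aryl silyl ether may cleave slowly under buffered acidic fluoride, and long exposure would allow ionisation of the allylic carbinol, isomerisation of the skipped enone or air oxidation of the hydroquinone. The fallback sets out from 16 and returns at 32. The carbinol is unmasked early, on the robust stannane, with Bu4NF in THF to give the hydroxy stannane F7. F7 is coupled with 29 and 30 under the conditions of step 15, which tolerate a free alcohol, to give the bis-silyl ketone F8. The two phenolic silyl ethers of F8 are then removed selectively and quickly with KHF2 in MeOH at rt, a near-neutral reagent specific for aryl silyl ethers, to give 32.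

Further compounds
F1 | step 15 | (2E,6E,9R)-9-(tert-butyldimethylsilyloxy)-3,7,11-trimethyldodeca-2,6,10-trienal | O=C/C=C(C)/CC/C=C(C)/C[C@@H](O[Si](C)(C)C(C)(C)C)C=C(C)C
F2 | step 15 | {(E)-4-[2,5-bis(tert-butyldimethylsilyloxy)-3-methylphenyl]-2-methylbut-2-en-1-yl}barium chloride | Cc1cc(O[Si](C)(C)C(C)(C)C)cc(C/C=C(\C)C[Ba]Cl)c1O[Si](C)(C)C(C)(C)C
F3 | step 15 | (2E,6E,10E,13R)-1-[2,5-bis(tert-butyldimethylsilyloxy)-3-methylphenyl]-13-(tert-butyldimethylsilyloxy)-3,7,11,15-tetramethylhexadeca-2,6,10,14-tetraen-5-ol (both C5 epimers) | CC(C)=C[C@H](O[Si](C)(C)C(C)(C)C)C/C(C)=C/CC/C(C)=C/C(O)C/C(C)=C/Cc1cc(O[Si](C)(C)C(C)(C)C)cc(C)c1O[Si](C)(C)C(C)(C)C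
F4 | step 13 | 1-[2,5-bis(tert-butyldimethylsilyloxy)-3-methylphenyl]-3-methylbutane-2,3-diol (racemic) | Cc1cc(O[Si](C)(C)C(C)(C)C)cc(CC(O)C(C)(C)O)c1O[Si](C)(C)C(C)(C)C
F5 | step 13 | 2-[2,5-bis(tert-butyldimethylsilyloxy)-3-methylphenyl]acetaldehyde | Cc1cc(O[Si](C)(C)C(C)(C)C)cc(CC=O)c1O[Si](C)(C)C(C)(C)C
F6 | step 13 | ethyl (E)-4-[2,5-bis(tert-butyldimethylsilyloxy)-3-methylphenyl]-2-methylbut-2-enoate | CCOC(=O)/C(C)=C/Cc1cc(O[Si](C)(C)C(C)(C)C)cc(C)c1O[Si](C)(C)C(C)(C)C
F7 | step 16 | (4R,6E,10E)-2,6,10-trimethyl-11-(tributylstannyl)undeca-2,6,10-trien-4-ol | CCCC[Sn](CCCC)(CCCC)/C=C(C)/CC/C=C(C)/C[C@@H](O)C=C(C)C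
F8 | step 16 | (2E,6E,10E,13R)-1-[2,5-bis(tert-butyldimethylsilyloxy)-3-methylphenyl]-13-hydroxy-3,7,11,15-tetramethylhexadeca-2,6,10,14-tetraen-5-one | CC(C)=C[C@H](O)C/C(C)=C/CC/C(C)=C/C(=O)C/C(C)=C/Cc1cc(O[Si](C)(C)C(C)(C)C)cc(C)c1O[Si](C)(C)C(C)(C)C
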